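**Retrosynthetic overview**
1. The last step is hydrogenolysis of three benzyl ethers (5-O, 7-O, 8-O) on the finished isoflavone skeleton.
2. The key disconnection is C3–C1'. Two carbons that are both nucleophilic are joined oxidatively: the α-carbon of an o-hydroxyaryl enaminone (ring A plus C4, C3, C2) and C5 of commercial 2,3-dimethoxyphenol (ring B). The phenol is polarity-reversed by dearomatisation to its o-quinone monoketal. The same operation closes ring C (O1–C2) and rearomatises ring B with the 3'-OH free.
3. Enabling feature: in ring B, C1' lies para to C4' (OMe) and meta to C3' (OH). It is therefore the β-carbon of the 2,4-dienone (C3'=O, ketal at C4') formed on oxidation. C5'-OMe blocks the δ-carbon. C3 of ring C is the α-carbon of the vinylogous amide O=C4–C3=C2–N, and C2 then accepts the C8a–OH.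
4. Ring A comes from phloroacetophenone. C8–O is installed by ring formylation and Dakin oxidation, C6–OMe by Elbs oxidation and methylation. The chelated OH is kept free throughout and becomes O1.
5. Ring order: rings A and B are bought as arenes. Ring B is dearomatised and rearomatised in the key step, and ring C forms last, in that same step.

Key step: step 8

Remark: the target SMILES holds no stereocentre, stereogenic axis or configurable double bond. The compound is achiral and there is no enantiomer to select. The only stereodescriptors in the route are the E double bonds of the enaminones.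

**Step 1**
Reactants: 1 2,4,6-trihydroxyacetophenone
Product: 3 3-acetyl-2,4,6-trihydroxybenzaldehyde, via iminium chloride 2 (not isolated)
Conditions: POCl3 (1.1 equiv), DMF, EtOAc, 0 °C → rt; then H2O, 60 °C
Reagents that add atoms: N,N-dimethylformamide, CN(C)C=O (formyl carbon); water, O (formyl oxygen)
Why: Vilsmeier–Haack formylation, in which the phloroglucinol ring is far more nucleophilic than the acetyl enol, its two free CH positions are equivalent, and the iminium group of 2 deactivates the ring against a second attack until it is hydrolysed.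

**Step 2**
Reactants: 3 3-acetyl-2,4,6-trihydroxybenzaldehyde
Product: 4 3-acetyl-4,6-bis(benzyloxy)-2-hydroxybenzaldehyde
Conditions: BnBr (2.1 equiv), K2CO3 (2.2 equiv), DMF, rt → 40 °C
Reagents that add atoms: benzyl bromide, BrCc1ccccc1
Why: Williamson etherification under weak base, in which the OH between acetyl and formyl is hydrogen-bonded to both carbonyl groups and flanked on both sides, so the two outer, more acidic and less hindered OH groups should be alkylated first.

**Step 3**
Reactants: 4 3-acetyl-4,6-bis(benzyloxy)-2-hydroxybenzaldehyde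
Product: 6 1-[4,6-bis(benzyloxy)-2,3-dihydroxyphenyl]ethanone, via aryl formate 5 (not isolated)
Conditions: 30% H2O2 (1.2 equiv), NaOH, THF–H2O, 0 °C, N2; then HCl
Reagents that add atoms: hydrogen peroxide, OO
Why: Dakin oxidation, in which hydroperoxide adds to the o-hydroxy-activated formyl group faster than to the methyl ketone, aryl migration gives formate 5, and this is saponified in the same flask.

**Step 4**
Reactants: 6 1-[4,6-bis(benzyloxy)-2,3-dihydroxyphenyl]ethanone
Product: 7 1-[3,4,6-tris(benzyloxy)-2-hydroxyphenyl]ethanone
Conditions: BnBr (1.05 equiv), K2CO3 (1.1 equiv), acetone, reflux, N2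
Reagents that add atoms: benzyl bromide, BrCc1ccccc1
Why: Williamson etherification, in which the 2-OH is chelated to the acetyl carbonyl, so one equivalent of benzyl bromide should take the free 3-OH.

**Step 5**
Reactants: 7 1-[3,4,6-tris(benzyloxy)-2-hydroxyphenyl]ethanone
Product: 9 1-[3,4,6-tris(benzyloxy)-2,5-dihydroxyphenyl]ethanone, via aryl sulfate 8 (not isolated)
Conditions: K2S2O8 (1.1 equiv), aq NaOH, pyridine, 0 °C → rt; then 2 M HCl, 70 °C
Reagents that add atoms: potassium peroxodisulfate, [K+].[K+].[O-]S(=O)(=O)OOS(=O)(=O)[O-]
Why: Elbs persulfate oxidation, in which the phenoxide attacks the peroxide oxygen through its para carbon (the only free ring position) to give sulfate 8, which dilute acid hydrolyses, a transformation that is classical for the corresponding trimethyl ether.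

**Step 6**
Reactants: 9 1-[3,4,6-tris(benzyloxy)-2,5-dihydroxyphenyl]ethanone
Product: 10 1-[3,4,6-tris(benzyloxy)-2-hydroxy-5-methoxyphenyl]ethanone
Conditions: MeI (1.1 equiv), K2CO3 (1.1 equiv), acetone, reflux, N2
Reagents that add atoms: iodomethane, CI
Why: Selective Williamson O-methylation, in which the 5-OH is the only non-chelated phenol and should react before the 2-OH bound to the acetyl carbonyl.

**Step 7**
Reactants: 10 1-[3,4,6-tris(benzyloxy)-2-hydroxy-5-methoxyphenyl]ethanone
Product: 11 (E)-3-(dimethylamino)-1-[3,4,6-tris(benzyloxy)-2-hydroxy-5-methoxyphenyl]prop-2-en-1-one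
Conditions: DMF-DMA (4 equiv), toluene, 95 °C
Reagents that add atoms: N,N-dimethylformamide dimethyl acetal, COC(OC)N(C)C
Why: Enaminone formation by condensation of the acetyl CH3 with an amide acetal, the standard entry to o-hydroxyaryl enaminones, which gives the E isomer and leaves the chelated phenol and the benzyl ethers untouched.

**Step 8**
Reactants: 11 (E)-3-(dimethylamino)-1-[3,4,6-tris(benzyloxy)-2-hydroxy-5-methoxyphenyl]prop-2-en-1-one; 12 2,3-dimethoxyphenol
Product: 16 5,7,8-tris(benzyloxy)-3-(3-hydroxy-4,5-dimethoxyphenyl)-6-methoxy-4H-chromen-4-one, via masked o-benzoquinone 13 (not isolated), via Michael adduct 14 (not isolated), via α-aryl enaminone 15 (not isolated)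
Conditions: 12 (1.6 equiv), PhI(OAc)2 (1.5 equiv), MeOH, 0 °C, 20 min; then 11 (1 equiv) in CH2Cl2, 0 → 40 °C; then TsOH·H2O (10 mol %), 40 °C
Reagents that add atoms: methanol, CO (second ketal OMe of 13; either ketal OMe can end as the 4'-OMe of 16)
Why: Proposed new method: PhI(OAc)2 in MeOH first dearomatises 12 at its OMe-bearing ortho carbon to the masked o-benzoquinone 13 (a known oxidation), which turns the inherently nucleophilic C5 of the phenol into the β-carbon of a 2,4-dienone, and the α-carbon of the vinylogous amide 11 then adds to it in a Stork-enamine-type Michael addition to give 14. Acid-assisted 1,4-loss of one ketal methanol plus enolisation rearomatises ring B to 15, the same α-aryl enaminone through which the deoxybenzoin/DMF-DMA isoflavone synthesis runs, and ring C then closes by attack of the chelated 2-OH on the aminomethine carbon (6-endo-trig addition–elimination, Me2NH leaves). The closest known reaction types are the Michael addition/aromatisation of indoles, electron-rich arenes and 1,3-dicarbonyls on masked o-benzoquinones, the first C–C bond formation of the Nenitzescu reaction (enaminone carbon onto a quinone), and the domino α-functionalisation/chromone annulation of o-hydroxyaryl enaminones with other electrophiles, but an enaminone has not been joined to a masked o-benzoquinone in this way. No stereocentre remains, since the one ring carbon that becomes sp3 in 14 is flattened again on aromatisation. The step needs site selectivity on 13, which is secured by the C5 methoxy group: it blocks the δ-carbon (needed for 1,6-addition and for the [4+2] mode), should slow Diels–Alder self-dimerisation and leaves C3 as the only open electrophilic CH, while a medium that stays only weakly acidic (AcOH) until the C–C bond is made avoids ketal ionisation and attack para to the oxygen. Chemoselectivity is secured by using the oxidant as the limiting reagent before 11 is added, so that neither the enaminone nor the electron-rich ring A meets iodine(III), and by the released acetic acid, which ties up Me2NH.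

**Step 9**
Reactants: 16 5,7,8-tris(benzyloxy)-3-(3-hydroxy-4,5-dimethoxyphenyl)-6-methoxy-4H-chromen-4-one
Product: 17 5,7,8,3'-tetrahydroxy-6,4',5'-trimethoxyisoflavone
Conditions: H2 (1 atm), 10% Pd/C, EtOAc–MeOH, rt; filtration and work-up under Ar
Reagents that add atoms: none
Why: Catalytic hydrogenolysis of aryl benzyl ethers, a neutral method that leaves the methyl ethers and, when stopped at full debenzylation, the C2=C3 bond intact and avoids the acid-induced Wessely–Moser ring opening and reclosure that could scramble the ring A pattern.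

**Compound list**
1 | 2,4,6-trihydroxyacetophenone | CC(=O)c1c(O)cc(O)cc1O | starting material
2 | [(3-acetyl-2,4,6-trihydroxyphenyl)methylidene]dimethylammonium chloride | CC(=O)c1c(O)c(C=[N+](C)C)c(O)cc1O.[Cl-] | intermediate
3 | 3-acetyl-2,4,6-trihydroxybenzaldehyde | CC(=O)c1c(O)c(C=O)c(O)cc1O | intermediate
4 | 3-acetyl-4,6-bis(benzyloxy)-2-hydroxybenzaldehyde | CC(=O)c1c(O)c(C=O)c(OCc2ccccc2)cc1OCc1ccccc1 | intermediate
5 | 3-acetyl-4,6-bis(benzyloxy)-2-hydroxyphenyl formate | CC(=O)c1c(O)c(OC=O)c(OCc2ccccc2)cc1OCc1ccccc1 | intermediate
6 | 1-[4,6-bis(benzyloxy)-2,3-dihydroxyphenyl]ethanone | CC(=O)c1c(O)c(O)c(OCc2ccccc2)cc1OCc1ccccc1 | intermediate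
7 | 1-[3,4,6-tris(benzyloxy)-2-hydroxyphenyl]ethanone | CC(=O)c1c(O)c(OCc2ccccc2)c(OCc2ccccc2)cc1OCc1ccccc1 | intermediate
8 | potassium 3-acetyl-2,5,6-tris(benzyloxy)-4-hydroxyphenyl sulfate | CC(=O)c1c(O)c(OCc2ccccc2)c(OCc2ccccc2)c(OS(=O)(=O)[O-])c1OCc1ccccc1.[K+] | intermediate
9 | 1-[3,4,6-tris(benzyloxy)-2,5-dihydroxyphenyl]ethanone | CC(=O)c1c(O)c(OCc2ccccc2)c(OCc2ccccc2)c(O)c1OCc1ccccc1 | intermediate
10 | 1-[3,4,6-tris(benzyloxy)-2-hydroxy-5-methoxyphenyl]ethanone | CC(=O)c1c(O)c(OCc2ccccc2)c(OCc2ccccc2)c(OC)c1OCc1ccccc1 | intermediate
11 | (E)-3-(dimethylamino)-1-[3,4,6-tris(benzyloxy)-2-hydroxy-5-methoxyphenyl]prop-2-en-1-one | CN(C)/C=C/C(=O)c1c(O)c(OCc2ccccc2)c(OCc2ccccc2)c(OC)c1OCc1ccccc1 | intermediate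
12 | 2,3-dimethoxyphenol | COc1cccc(O)c1OC | starting material
13 | 5,6,6-trimethoxycyclohexa-2,4-dien-1-one | COC1=CC=CC(=O)C1(OC)OC | intermediate
14 | (E)-3-(dimethylamino)-1-[3,4,6-tris(benzyloxy)-2-hydroxy-5-methoxyphenyl]-2-(3,4,4-trimethoxy-5-oxocyclohex-2-en-1-yl)prop-2-en-1-one (racemic at the ring carbon, centre lost on aromatisation) | CN(C)/C=C(\C1CC(=O)C(OC)(OC)C(OC)=C1)C(=O)c1c(O)c(OCc2ccccc2)c(OCc2ccccc2)c(OC)c1OCc1ccccc1 | intermediate
15 | (E)-3-(dimethylamino)-2-(3-hydroxy-4,5-dimethoxyphenyl)-1-[3,4,6-tris(benzyloxy)-2-hydroxy-5-methoxyphenyl]prop-2-en-1-one | CN(C)/C=C(\c1cc(O)c(OC)c(OC)c1)C(=O)c1c(O)c(OCc2ccccc2)c(OCc2ccccc2)c(OC)c1OCc1ccccc1 | intermediate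
16 | 5,7,8-tris(benzyloxy)-3-(3-hydroxy-4,5-dimethoxyphenyl)-6-methoxy-4H-chromen-4-one | COc1cc(-c2coc3c(OCc4ccccc4)c(OCc4ccccc4)c(OC)c(OCc4ccccc4)c3c2=O)cc(O)c1OC | intermediate
17 | 5,7,8,3'-tetrahydroxy-6,4',5'-trimethoxyisoflavone | COc1cc(-c2coc3c(O)c(O)c(OC)c(O)c3c2=O)cc(O)c1OC | target

**Total step count:** 9. **Longest linear sequence:** 9 steps (1 → 17). Compound 12 enters at step 8 without prior steps.

**Steps most likely to fail**

1. **Step 8 (proposed new method).**
   - Risk: the conjugate addition may be too slow or too reversible. Diels–Alder self-dimerisation of the dienone, capture of the dienone by released amine, or acid cyclisation of the enaminone before arylation could then take over. Methanol might also attack para instead of ortho during the phenol oxidation.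
   - Fallback (known chemistry): it sets out from 11 and 12 and comes back at 16.
     - From 11, iodine in CHCl3 at rt should give, by iodination and cyclisation, 5,7,8-tris(benzyloxy)-3-iodo-6-methoxy-4H-chromen-4-one F1.
     - From 12, sterically controlled iridium-catalysed C–H borylation ([Ir(OMe)(cod)]2, dtbpy, B2pin2, THF, 80 °C) should give 2,3-dimethoxy-5-(4,4,5,5-tetramethyl-1,3,2-dioxaborolan-2-yl)phenol F2. The phenol is masked in the flask as its O-boryl ester and freed on work-up.
     - Suzuki–Miyaura coupling of the two (Pd(dppf)Cl2, K2CO3, dioxane–H2O, 80 °C) forms the same C3–C1' bond.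

2. **Step 5.**
   - Risk: low conversion from poor solubility of the tribenzylated phenoxide in aqueous alkali, over-oxidation of the hydroquinone once formed, and partial loss of benzyl groups during the acid hydrolysis.
   - Fallback: it sets out from 7 and comes back at 10, bypassing 9 and step 6.
     - Electrophilic bromination of the only free ring position (NBS, MeCN, 0 °C) should give 1-[3,4,6-tris(benzyloxy)-5-bromo-2-hydroxyphenyl]ethanone F3.
     - Copper(I)-catalysed Ullmann-type methoxylation (NaOMe, CuBr, DMF–MeOH, 110 °C) then installs the methoxy group directly.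

3. **Step 2.**
   - Risk: loss of site selectivity, by alkylation of the central OH, over-alkylation, or C-benzylation of the ring.
   - Fallback: it sets out from 1 and comes back at 4, bypassing 3 by inverting the order of events.
     - Dibenzylation of 1 (BnBr 2 equiv, K2CO3, DMF) leaves its single chelated OH and should give 1-[2,4-bis(benzyloxy)-6-hydroxyphenyl]ethanone F4.
     - Ortho-specific formylation of its magnesium phenoxide (MgCl2, Et3N, paraformaldehyde, MeCN, reflux; Casnati–Skattebøl reaction) can only go to the carbon next to the free OH.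

**Further compounds**
F1 | step 8 | 5,7,8-tris(benzyloxy)-3-iodo-6-methoxy-4H-chromen-4-one | COc1c(OCc2ccccc2)c(OCc2ccccc2)c2occ(I)c(=O)c2c1OCc1ccccc1
F2 | step 8 | 2,3-dimethoxy-5-(4,4,5,5-tetramethyl-1,3,2-dioxaborolan-2-yl)phenol | COc1cc(B2OC(C)(C)C(C)(C)O2)cc(O)c1OC
F3 | step 5 | 1-[3,4,6-tris(benzyloxy)-5-bromo-2-hydroxyphenyl]ethanone | CC(=O)c1c(O)c(OCc2ccccc2)c(OCc2ccccc2)c(Br)c1OCc1ccccc1
F4 | step 2 | 1-[2,4-bis(benzyloxy)-6-hydroxyphenyl]ethanone | CC(=O)c1c(O)cc(OCc2ccccc2)cc1OCc1ccccc1
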